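**Plan**

1. Locants follow germacranolide numbering: C2 is the hemiketal carbon, C5 the oxolane O–CH, C6/C7 the lactone ring fusion, C8 the tiglate carbinol, C4=C15 and C10=C14 the ring exo-methylenes, C11=C13/C12 the α-methylene lactone. The retrosynthesis cuts the oxolane C2–O bond first, then both C–C bonds at C2 (C1–C2 and C2–C3), which removes C2 as carbon monoxide and leaves a C1 allylic chloride and a C3 allylstannane on the lactone core. Further cuts are C4–C5, C8–C9 and C7–C8.
2. Enabling feature: C2 lies between two CH2 groups (C1 and C3) that are each a terminus of a 2-substituted allyl unit (C14=C10–C1 and C15=C4–C3), whose two CH2 termini are equivalent, so no regiochemical question arises. The C5 hydroxyl sits γ to C2, so the diallyl ketone formed by CO insertion is captured at once as the five-membered hemiketal.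
3. Forward: the γ-lactone comes from a chiral-pool butenolide. Conjugate addition and methylenation complete the lactone core; the C8 arm (allylic chloride, tiglate) and then the C5 arm (allylstannane) are attached. CO is stitched between the two arms to close the ten-membered carbocycle, and the oxolane closes last in the same operation.
4. Stereochemistry: C6 from (5S)-5-(hydroxymethyl)furan-2(5H)-one; C7 by trans conjugate addition; C8 by catalyst-controlled Keck allylation; C5 by Felkin–Anh reduction of the C5 ketone; C2 follows from C5 because the six-carbon bridge can span the oxolane only cis.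

Key step: step 15

Remark: the closed hemiketal is taken as the stable ring tautomer of the ten-membered γ-hydroxy ketone, as drawn for the target, so no separate cyclisation operation is planned.

**Route**

Step 1
Reactants: 1 (5S)-5-(hydroxymethyl)furan-2(5H)-one
Product: 2 (5S)-5-[(tert-butyldimethylsilyloxy)methyl]furan-2(5H)-one
Conditions: TBSCl, imidazole, DMF, 0 °C to rt
Reagents that add atoms: tert-butyldimethylsilyl chloride, CC(C)(C)[Si](C)(C)Cl
Why: Silyl ether formation masks the primary C5 hydroxyl for the organometallic and enolate steps without touching the C6 stereocentre.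

Step 2
Reactants: 2 (5S)-5-[(tert-butyldimethylsilyloxy)methyl]furan-2(5H)-one
Product: 3 (4R,5S)-5-[(tert-butyldimethylsilyloxy)methyl]-4-(2-methylprop-1-en-1-yl)oxolan-2-one
Conditions: Me2C=CHMgBr, CuBr·SMe2 (15 mol %), THF, −78 °C; aq NH4Cl
Reagents that add atoms: 2-methylprop-1-en-1-ylmagnesium bromide, CC(C)=C[Mg]Br
Why: Copper-catalysed conjugate addition of the Grignard reagent to the butenolide should occur anti to the silyloxymethyl group and set C7 trans (4R); the 2-methylpropenyl group is a latent formyl group that ozone cleaves far faster than an α-methylene lactone.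

Step 3
Reactants: 3 (4R,5S)-5-[(tert-butyldimethylsilyloxy)methyl]-4-(2-methylprop-1-en-1-yl)oxolan-2-one
Product: 7 (4S,5S)-5-[(tert-butyldimethylsilyloxy)methyl]-3-methylidene-4-(2-methylprop-1-en-1-yl)oxolan-2-one, via lithium enolate 4 (not isolated), via Mannich base 5 (not isolated), via ammonium iodide 6 (not isolated)
Conditions: LiN(SiMe3)2, THF, −78 °C; CH2=NMe2+ I−, −78 °C to rt; MeI, MeOH, rt; aq NaHCO3, CH2Cl2, rt
Reagents that add atoms: N,N-dimethylmethyleneiminium iodide, C[N+](C)=C.[I-]; iodomethane, CI (its methyl group enters intermediate 6 only)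
Why: Eschenmoser methylenation (Mannich reaction of the lithium enolate, N-methylation, mild base-induced elimination) installs the C11=C13 exo-methylene; only the lactone α-position is deprotonated, so C7 is untouched.

Step 4
Reactants: 7 (4S,5S)-5-[(tert-butyldimethylsilyloxy)methyl]-3-methylidene-4-(2-methylprop-1-en-1-yl)oxolan-2-one
Product: 9 (2S,3S)-2-[(tert-butyldimethylsilyloxy)methyl]-4-methylidene-5-oxooxolane-3-carbaldehyde, via ozonide 8 (not isolated)
Conditions: O3, CH2Cl2, −78 °C (Sudan Red 7B end point); Me2S, −78 °C to rt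
Reagents that add atoms: ozone, [O-][O+]=O
Why: Ozonolysis with reductive work-up should cleave the electron-rich trisubstituted alkene selectively beside the electron-poor α-methylene lactone and unmask the C8 aldehyde, which is used crude and cold because C7–H is now acidic.

Step 5
Reactants: 10 3-chloro-2-(chloromethyl)prop-1-ene
Product: 11 tributyl[2-(chloromethyl)prop-2-en-1-yl]stannane
Conditions: Bu3SnH, LiN(iPr)2, THF, 0 °C; then 10 (3 equiv), −78 °C
Reagents that add atoms: tributyltin hydride, CCCC[SnH](CCCC)CCCC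
Why: SN2 substitution of one allylic chloride by the stannyl anion (excess dichloride suppresses double substitution) gives the bifunctional allylstannane/allylic chloride reagent.

Step 6
Reactants: 9 (2S,3S)-2-[(tert-butyldimethylsilyloxy)methyl]-4-methylidene-5-oxooxolane-3-carbaldehyde; 11 tributyl[2-(chloromethyl)prop-2-en-1-yl]stannane
Product: 12 (4R,5S)-5-[(tert-butyldimethylsilyloxy)methyl]-4-[(1S)-3-(chloromethyl)-1-hydroxybut-3-en-1-yl]-3-methylideneoxolan-2-one
Conditions: (S)-BINOL (20 mol %), Ti(OiPr)4 (10 mol %), 4 Å MS, CH2Cl2, −20 °C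
Reagents that add atoms: none
Why: Keck asymmetric allylation (BINOL/Ti(OiPr)4-catalysed allylstannane addition) should deliver the allyl group to the Si face of the aldehyde under catalyst control and set 8S, while the allylic chloride of the reagent is inert to the mild Lewis acid and is kept as the later electrophile.

Step 7
Reactants: 12 (4R,5S)-5-[(tert-butyldimethylsilyloxy)methyl]-4-[(1S)-3-(chloromethyl)-1-hydroxybut-3-en-1-yl]-3-methylideneoxolan-2-one
Product: 13 (1S)-1-{(2S,3R)-2-[(tert-butyldimethylsilyloxy)methyl]-4-methylidene-5-oxooxolan-3-yl}-3-(chloromethyl)but-3-en-1-yl (2E)-2-methylbut-2-enoate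
Conditions: tigloyl chloride, pyridine, DMAP (cat.), CH2Cl2, 0 °C to rt
Reagents that add atoms: (2E)-2-methylbut-2-enoyl chloride, C/C=C(\C)C(Cl)=O
Why: DMAP-catalysed acylation of the secondary alcohol installs the tiglate with retention at C8 and keeps O8 from interfering at palladium later.

Step 8
Reactants: 13 (1S)-1-{(2S,3R)-2-[(tert-butyldimethylsilyloxy)methyl]-4-methylidene-5-oxooxolan-3-yl}-3-(chloromethyl)but-3-en-1-yl (2E)-2-methylbut-2-enoate
Product: 14 (1S)-3-(chloromethyl)-1-[(2S,3R)-2-(hydroxymethyl)-4-methylidene-5-oxooxolan-3-yl]but-3-en-1-yl (2E)-2-methylbut-2-enoate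
Conditions: HF·pyridine, pyridine, THF, 0 °C to rt
Reagents that add atoms: none
Why: Fluoride-mediated desilylation under buffered conditions frees the primary C5 alcohol without affecting the ester, lactone, allylic chloride or Michael acceptor.

Step 9
Reactants: 14 (1S)-3-(chloromethyl)-1-[(2S,3R)-2-(hydroxymethyl)-4-methylidene-5-oxooxolan-3-yl]but-3-en-1-yl (2E)-2-methylbut-2-enoate
Product: 15 (1S)-3-(chloromethyl)-1-[(2S,3R)-2-formyl-4-methylidene-5-oxooxolan-3-yl]but-3-en-1-yl (2E)-2-methylbut-2-enoate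
Conditions: Dess–Martin periodinane, NaHCO3, CH2Cl2, 0 °C to rt
Reagents that add atoms: none
Why: Dess–Martin oxidation gives the α-acyloxy aldehyde under neutral buffered conditions that avoid epimerisation at C6.

Step 10
Reactants: 15 (1S)-3-(chloromethyl)-1-[(2S,3R)-2-formyl-4-methylidene-5-oxooxolan-3-yl]but-3-en-1-yl (2E)-2-methylbut-2-enoate
Product: 16 (1S)-3-(chloromethyl)-1-[(2S,3R)-2-{(1RS)-1-hydroxy-2-[(trimethylsilyl)methyl]prop-2-en-1-yl}-4-methylidene-5-oxooxolan-3-yl]but-3-en-1-yl (2E)-2-methylbut-2-enoate (both carbinol epimers)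
Conditions: CH2=C(MgBr)CH2SiMe3 (from the bromide and Mg, THF), THF, −78 °C; aq NH4Cl
Reagents that add atoms: (2-bromoprop-2-en-1-yl)trimethylsilane, C=C(Br)C[Si](C)(C)C (used as its Grignard reagent)
Why: Chemoselective Grignard 1,2-addition to the aldehyde at low temperature attaches the C4 unit already carrying the allylsilane; the carbinol configuration is irrelevant because it is erased in step 11.

Step 11
Reactants: 16 (1S)-3-(chloromethyl)-1-[(2S,3R)-2-{(1RS)-1-hydroxy-2-[(trimethylsilyl)methyl]prop-2-en-1-yl}-4-methylidene-5-oxooxolan-3-yl]but-3-en-1-yl (2E)-2-methylbut-2-enoate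
Product: 17 (1S)-3-(chloromethyl)-1-[(2S,3R)-4-methylidene-5-oxo-2-{2-[(trimethylsilyl)methyl]prop-2-enoyl}oxolan-3-yl]but-3-en-1-yl (2E)-2-methylbut-2-enoate
Conditions: Dess–Martin periodinane, NaHCO3, CH2Cl2, 0 °C
Reagents that add atoms: none
Why: Dess–Martin oxidation gives the enone so that C5 can be set by hydride addition, since direct carbon addition to the aldehyde would favour the wrong (5,6-anti) isomer.

Step 12
Reactants: 17 (1S)-3-(chloromethyl)-1-[(2S,3R)-4-methylidene-5-oxo-2-{2-[(trimethylsilyl)methyl]prop-2-enoyl}oxolan-3-yl]but-3-en-1-yl (2E)-2-methylbut-2-enoate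
Product: 18 (1S)-3-(chloromethyl)-1-[(2S,3R)-2-{(1S)-1-hydroxy-2-[(trimethylsilyl)methyl]prop-2-en-1-yl}-4-methylidene-5-oxooxolan-3-yl]but-3-en-1-yl (2E)-2-methylbut-2-enoate
Conditions: NaBH4, CeCl3·7H2O, MeOH, −78 °C
Reagents that add atoms: none
Why: Luche reduction (1,2-selective) under polar Felkin–Anh control, with hydride entering anti to the C6–O bond, should give the 5,6-syn (5S) carbinol, as is typical of hydride reductions of 5-acyl-γ-lactones, and the cold conditions should spare the α-methylene lactone.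

Step 13
Reactants: 18 (1S)-3-(chloromethyl)-1-[(2S,3R)-2-{(1S)-1-hydroxy-2-[(trimethylsilyl)methyl]prop-2-en-1-yl}-4-methylidene-5-oxooxolan-3-yl]but-3-en-1-yl (2E)-2-methylbut-2-enoate
Product: 19 (1S)-1-{(2S,3R)-2-[(1S)-2-(bromomethyl)-1-hydroxyprop-2-en-1-yl]-4-methylidene-5-oxooxolan-3-yl}-3-(chloromethyl)but-3-en-1-yl (2E)-2-methylbut-2-enoate
Conditions: NBS, propylene oxide, CH2Cl2, −78 °C
Reagents that add atoms: N-bromosuccinimide, BrN1C(=O)CCC1=O
Why: Bromodesilylation of the allylsilane (electrophilic SE2′ substitution) is far faster than bromination of the other, electron-poorer alkenes; the allyl unit is symmetrical, so the allylic transposition does not change the constitution.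

Step 14
Reactants: 19 (1S)-1-{(2S,3R)-2-[(1S)-2-(bromomethyl)-1-hydroxyprop-2-en-1-yl]-4-methylidene-5-oxooxolan-3-yl}-3-(chloromethyl)but-3-en-1-yl (2E)-2-methylbut-2-enoate
Product: 20 (1S)-3-(chloromethyl)-1-[(2S,3R)-2-{(1S)-1-hydroxy-2-[(tributylstannyl)methyl]prop-2-en-1-yl}-4-methylidene-5-oxooxolan-3-yl]but-3-en-1-yl (2E)-2-methylbut-2-enoate
Conditions: Zn dust, Bu3SnCl, THF/sat. aq NH4Cl, rt
Reagents that add atoms: tributyltin chloride, CCCC[Sn](Cl)(CCCC)CCCC
Why: Barbier-type zinc-mediated stannylation: zinc should insert into the allylic bromide much faster than into the allylic chloride, and trapping of the transient allylzinc by Bu3SnCl inverts the polarity of the C3 terminus while tolerating the free hydroxyl, esters and lactone.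

Step 15
Reactants: 20 (1S)-3-(chloromethyl)-1-[(2S,3R)-2-{(1S)-1-hydroxy-2-[(tributylstannyl)methyl]prop-2-en-1-yl}-4-methylidene-5-oxooxolan-3-yl]but-3-en-1-yl (2E)-2-methylbut-2-enoate
Product: 22 CNP0307443.2 (2S,5S,6S,7R,8S)-2-hydroxy-2,5-epoxygermacra-4(15),10(14),11(13)-trien-12,6-olide 8-[(2E)-2-methylbut-2-enoate], via macrocyclic ketone 21 (not isolated)
Conditions: Pd2(dba)3 (5 mol %), AsPh3 (20 mol %), CO (3 atm), THF (2 mM, syringe-pump addition of 20), 50 °C
Reagents that add atoms: carbon monoxide, [C-]#[O+]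
Why: Proposed new method: zerovalent palladium ionises the allylic chloride to a 2-substituted η3-allyl complex with equivalent CH2 termini, CO inserts to give a β,γ-unsaturated acyl palladium species, and intramolecular tin-to-palladium transfer of the second 2-substituted allyl group followed by reductive elimination joins C1 and C3 to the inserted carbon as the ten-membered bis(β,γ-unsaturated) ketone 21. The closest known reaction type is the intermolecular palladium-catalysed carbonylative Stille coupling of allyl chlorides with allylstannanes to diallyl ketones, together with carbonylative Stille macrocyclisations of alkenyl triflates with alkenylstannanes; the new element is the allyl/allyl pairing in a ring-closing mode. The carbocycle is closed as a ten-membered ring by acyl–allyl reductive elimination at the metal, and the oxolane is closed last by spontaneous 5-exo-trig addition of the C5 hydroxyl to the C2 ketone. The only new stereocentre, the hemiketal carbon, is fixed by C5 because the six-carbon bridge can span the oxolane only cis, so 2S follows from 5S under thermodynamic control. The step needs CO insertion to outrun direct allyl–allyl coupling (CO pressure and the slow reductive elimination of bis-allyl palladium), ring closure to outrun oligomerisation (slow addition at millimolar concentration) and no drift of the β,γ-alkenes into conjugation (neutral conditions and immediate capture of the ketone as hemiketal); either allyl unit may react with or without allylic transposition without changing the product, because both are 2-substituted with identical termini.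

**Compound list**

1 | (5S)-5-(hydroxymethyl)furan-2(5H)-one | C1=CC(=O)O[C@@H]1CO | starting material
2 | (5S)-5-[(tert-butyldimethylsilyloxy)methyl]furan-2(5H)-one | C1=CC(=O)O[C@@H]1CO[Si](C)(C)C(C)(C)C | intermediate
3 | (4R,5S)-5-[(tert-butyldimethylsilyloxy)methyl]-4-(2-methylprop-1-en-1-yl)oxolan-2-one (4,5-trans) | CC(C)=C[C@H]1CC(=O)O[C@@H]1CO[Si](C)(C)C(C)(C)C | intermediate
4 | lithium enolate of 3 (ring stereocentres unchanged) | CC(C)=C[C@H]1C=C(O[Li])O[C@@H]1CO[Si](C)(C)C(C)(C)C | intermediate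
5 | 3-[(dimethylamino)methyl] derivative of 3 (Mannich base, epimers at the new α-carbon) | CC(C)=C[C@H]1C(CN(C)C)C(=O)O[C@@H]1CO[Si](C)(C)C(C)(C)C | intermediate
6 | N-methylated Mannich base, trimethylammonium iodide | CC(C)=C[C@H]1C(C[N+](C)(C)C)C(=O)O[C@@H]1CO[Si](C)(C)C(C)(C)C.[I-] | intermediate
7 | (4S,5S)-5-[(tert-butyldimethylsilyloxy)methyl]-3-methylidene-4-(2-methylprop-1-en-1-yl)oxolan-2-one | CC(C)=C[C@H]1C(=C)C(=O)O[C@@H]1CO[Si](C)(C)C(C)(C)C | intermediate
8 | ozonide of 7 (3,3-dimethyl-1,2,4-trioxolan-5-yl group in place of the 2-methylpropenyl group) | CC1(C)OOC(O1)[C@H]2C(=C)C(=O)O[C@@H]2CO[Si](C)(C)C(C)(C)C | intermediate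
9 | (2S,3S)-2-[(tert-butyldimethylsilyloxy)methyl]-4-methylidene-5-oxooxolane-3-carbaldehyde | O=C[C@H]1C(=C)C(=O)O[C@@H]1CO[Si](C)(C)C(C)(C)C | intermediate
10 | 3-chloro-2-(chloromethyl)prop-1-ene | ClCC(=C)CCl | starting material
11 | tributyl[2-(chloromethyl)prop-2-en-1-yl]stannane | ClCC(=C)C[Sn](CCCC)(CCCC)CCCC | intermediate
12 | (4R,5S)-5-[(tert-butyldimethylsilyloxy)methyl]-4-[(1S)-3-(chloromethyl)-1-hydroxybut-3-en-1-yl]-3-methylideneoxolan-2-one | ClCC(=C)C[C@H](O)[C@H]1C(=C)C(=O)O[C@@H]1CO[Si](C)(C)C(C)(C)C | intermediate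
13 | (1S)-1-{(2S,3R)-2-[(tert-butyldimethylsilyloxy)methyl]-4-methylidene-5-oxooxolan-3-yl}-3-(chloromethyl)but-3-en-1-yl (2E)-2-methylbut-2-enoate | ClCC(=C)C[C@H](OC(=O)/C(C)=C/C)[C@H]1C(=C)C(=O)O[C@@H]1CO[Si](C)(C)C(C)(C)C | intermediate
14 | (1S)-3-(chloromethyl)-1-[(2S,3R)-2-(hydroxymethyl)-4-methylidene-5-oxooxolan-3-yl]but-3-en-1-yl (2E)-2-methylbut-2-enoate | ClCC(=C)C[C@H](OC(=O)/C(C)=C/C)[C@H]1C(=C)C(=O)O[C@@H]1CO | intermediate
15 | (1S)-3-(chloromethyl)-1-[(2S,3R)-2-formyl-4-methylidene-5-oxooxolan-3-yl]but-3-en-1-yl (2E)-2-methylbut-2-enoate | ClCC(=C)C[C@H](OC(=O)/C(C)=C/C)[C@H]1C(=C)C(=O)O[C@@H]1C=O | intermediate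
16 | (1S)-3-(chloromethyl)-1-[(2S,3R)-2-{(1RS)-1-hydroxy-2-[(trimethylsilyl)methyl]prop-2-en-1-yl}-4-methylidene-5-oxooxolan-3-yl]but-3-en-1-yl (2E)-2-methylbut-2-enoate (both carbinol epimers) | ClCC(=C)C[C@H](OC(=O)/C(C)=C/C)[C@H]1C(=C)C(=O)O[C@@H]1C(O)C(=C)C[Si](C)(C)C | intermediate
17 | (1S)-3-(chloromethyl)-1-[(2S,3R)-4-methylidene-5-oxo-2-{2-[(trimethylsilyl)methyl]prop-2-enoyl}oxolan-3-yl]but-3-en-1-yl (2E)-2-methylbut-2-enoate | ClCC(=C)C[C@H](OC(=O)/C(C)=C/C)[C@H]1C(=C)C(=O)O[C@@H]1C(=O)C(=C)C[Si](C)(C)C | intermediate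
18 | (1S)-3-(chloromethyl)-1-[(2S,3R)-2-{(1S)-1-hydroxy-2-[(trimethylsilyl)methyl]prop-2-en-1-yl}-4-methylidene-5-oxooxolan-3-yl]but-3-en-1-yl (2E)-2-methylbut-2-enoate | ClCC(=C)C[C@H](OC(=O)/C(C)=C/C)[C@H]1C(=C)C(=O)O[C@@H]1[C@@H](O)C(=C)C[Si](C)(C)C | intermediate
19 | (1S)-1-{(2S,3R)-2-[(1S)-2-(bromomethyl)-1-hydroxyprop-2-en-1-yl]-4-methylidene-5-oxooxolan-3-yl}-3-(chloromethyl)but-3-en-1-yl (2E)-2-methylbut-2-enoate | ClCC(=C)C[C@H](OC(=O)/C(C)=C/C)[C@H]1C(=C)C(=O)O[C@@H]1[C@@H](O)C(=C)CBr | intermediate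
20 | (1S)-3-(chloromethyl)-1-[(2S,3R)-2-{(1S)-1-hydroxy-2-[(tributylstannyl)methyl]prop-2-en-1-yl}-4-methylidene-5-oxooxolan-3-yl]but-3-en-1-yl (2E)-2-methylbut-2-enoate | ClCC(=C)C[C@H](OC(=O)/C(C)=C/C)[C@H]1C(=C)C(=O)O[C@@H]1[C@@H](O)C(=C)C[Sn](CCCC)(CCCC)CCCC | intermediate
21 | (5S,6S,7R,8S)-5-hydroxy-2-oxogermacra-4(15),10(14),11(13)-trien-12,6-olide 8-[(2E)-2-methylbut-2-enoate] (open ten-membered hydroxy ketone) | C=C1C[C@H](OC(=O)/C(C)=C/C)[C@H]2C(=C)C(=O)O[C@@H]2[C@@H](O)C(=C)CC(=O)C1 | intermediate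
22 | CNP0307443.2, (2S,5S,6S,7R,8S)-2-hydroxy-2,5-epoxygermacra-4(15),10(14),11(13)-trien-12,6-olide 8-[(2E)-2-methylbut-2-enoate] | C=C1C[C@H](OC(=O)/C(C)=C/C)[C@H]2C(=C)C(=O)O[C@@H]2[C@H]2O[C@@](O)(C1)CC2=C | target

**Step count**

Total: 15 steps. Longest linear sequence: 14 steps (1 to 22 through steps 1–4 and 6–15); step 5 is a one-step side branch.

**Steps most likely to fail**

Step 15 (Proposed new method). What may go wrong: oligomerisation instead of ring closure, direct allyl–allyl coupling without CO uptake, or protodestannylation of the hydroxy allylstannane before transmetalation. Fallback with known chemistry, closing the ten-membered ring at C4–C5 instead: the route sets out from tiglate 13. Intermolecular carbonylative Stille coupling of its allylic chloride (Pd2(dba)3, CO, THF) with tributyl(2-bromoprop-2-en-1-yl)stannane F1 (made from 2,3-dibromopropene and Bu3SnLi) should give (1S)-7-bromo-1-{(2S,3R)-2-[(tert-butyldimethylsilyloxy)methyl]-4-methylidene-5-oxooxolan-3-yl}-3-methylidene-5-oxooct-7-en-1-yl (2E)-2-methylbut-2-enoate F2. HF·pyridine should then give the primary alcohol, (1S)-7-bromo-1-[(2S,3R)-2-(hydroxymethyl)-4-methylidene-5-oxooxolan-3-yl]-3-methylidene-5-oxooct-7-en-1-yl (2E)-2-methylbut-2-enoate F3, and Dess–Martin oxidation the aldehyde, (1S)-7-bromo-1-[(2S,3R)-2-formyl-4-methylidene-5-oxooxolan-3-yl]-3-methylidene-5-oxooct-7-en-1-yl (2E)-2-methylbut-2-enoate F4. Intramolecular Nozaki–Hiyama–Kishi reaction (CrCl2, NiCl2 cat., DMSO/THF, high dilution) would form the C4–C5 bond, and the chromium alkoxide would add across the ring to the C2 ketone, so that the oxolane is again the last ring to close and the route is rejoined at target 22. The C5 configuration would then depend on the macrocyclic transition state, which is the weak point of this alternative.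

Step 6. What may go wrong: poor facial selectivity, because the catalyst must override the bias of the α-branched, β-acyloxy aldehyde (expected 1,3-anti, i.e. 8R), and erosion of the aldehyde by enolisation during a slow catalytic reaction. Fallback that uses the substrate bias instead of fighting it: from aldehyde 9, fast BF3·OEt2-promoted addition of stannane 11 at −78 °C (or the antipodal (R)-BINOL/Ti(OiPr)4 catalyst) should give the epimeric alcohol (4R,5S)-5-[(tert-butyldimethylsilyloxy)methyl]-4-[(1R)-3-(chloromethyl)-1-hydroxybut-3-en-1-yl]-3-methylideneoxolan-2-one F5. Mitsunobu esterification with tiglic acid (PPh3, DIAD, THF) would install the tiglate with inversion and rejoin the route at 13.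

Step 12. What may go wrong: poor facial selectivity of hydride delivery to the enone, or competing conjugate reduction of the α-methylene lactone. Fallback that sets C5 by invertive substitution instead of reduction: the route sets out from the Grignard adducts 16 and skips steps 11 and 12. The epimers are separated; the 5S epimer is 18 itself. The 5R epimer, (1S)-3-(chloromethyl)-1-[(2S,3R)-2-{(1R)-1-hydroxy-2-[(trimethylsilyl)methyl]prop-2-en-1-yl}-4-methylidene-5-oxooxolan-3-yl]but-3-en-1-yl (2E)-2-methylbut-2-enoate F6, is inverted by Mitsunobu reaction with chloroacetic acid (PPh3, DIAD) to the chloroacetate, (1S)-1-[(2S,3R)-3-{(1S)-3-(chloromethyl)-1-[(2E)-2-methylbut-2-enoyloxy]but-3-en-1-yl}-4-methylidene-5-oxooxolan-2-yl]-2-[(trimethylsilyl)methyl]prop-2-en-1-yl chloroacetate F7. Mild methanolysis (NaHCO3, MeOH, 0 °C), which the hindered tiglate should survive, cleaves F7 and rejoins the route at 18.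

**Further compounds**

F1 | step 15 | tributyl(2-bromoprop-2-en-1-yl)stannane | BrC(=C)C[Sn](CCCC)(CCCC)CCCC
F2 | step 15 | (1S)-7-bromo-1-{(2S,3R)-2-[(tert-butyldimethylsilyloxy)methyl]-4-methylidene-5-oxooxolan-3-yl}-3-methylidene-5-oxooct-7-en-1-yl (2E)-2-methylbut-2-enoate | BrC(=C)CC(=O)CC(=C)C[C@H](OC(=O)/C(C)=C/C)[C@H]1C(=C)C(=O)O[C@@H]1CO[Si](C)(C)C(C)(C)C
F3 | step 15 | (1S)-7-bromo-1-[(2S,3R)-2-(hydroxymethyl)-4-methylidene-5-oxooxolan-3-yl]-3-methylidene-5-oxooct-7-en-1-yl (2E)-2-methylbut-2-enoate | BrC(=C)CC(=O)CC(=C)C[C@H](OC(=O)/C(C)=C/C)[C@H]1C(=C)C(=O)O[C@@H]1CO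
F4 | step 15 | (1S)-7-bromo-1-[(2S,3R)-2-formyl-4-methylidene-5-oxooxolan-3-yl]-3-methylidene-5-oxooct-7-en-1-yl (2E)-2-methylbut-2-enoate | BrC(=C)CC(=O)CC(=C)C[C@H](OC(=O)/C(C)=C/C)[C@H]1C(=C)C(=O)O[C@@H]1C=O
F5 | step 6 | (4R,5S)-5-[(tert-butyldimethylsilyloxy)methyl]-4-[(1R)-3-(chloromethyl)-1-hydroxybut-3-en-1-yl]-3-methylideneoxolan-2-one | ClCC(=C)C[C@@H](O)[C@H]1C(=C)C(=O)O[C@@H]1CO[Si](C)(C)C(C)(C)C
F6 | step 12 | (1S)-3-(chloromethyl)-1-[(2S,3R)-2-{(1R)-1-hydroxy-2-[(trimethylsilyl)methyl]prop-2-en-1-yl}-4-methylidene-5-oxooxolan-3-yl]but-3-en-1-yl (2E)-2-methylbut-2-enoate | ClCC(=C)C[C@H](OC(=O)/C(C)=C/C)[C@H]1C(=C)C(=O)O[C@@H]1[C@H](O)C(=C)C[Si](C)(C)C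
F7 | step 12 | (1S)-1-[(2S,3R)-3-{(1S)-3-(chloromethyl)-1-[(2E)-2-methylbut-2-enoyloxy]but-3-en-1-yl}-4-methylidene-5-oxooxolan-2-yl]-2-[(trimethylsilyl)methyl]prop-2-en-1-yl chloroacetate | ClCC(=C)C[C@H](OC(=O)/C(C)=C/C)[C@H]1C(=C)C(=O)O[C@@H]1[C@@H](OC(=O)CCl)C(=C)C[Si](C)(C)C
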